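The route cuts the 3(2H)-furanone (ring O, C10, C1, C2, C3; germacranolide numbering) at O–C3 and C1–C10, back to a methyl ketone (C10=O) and a masked 4-methylpent-4-en-2-ynoyl anion. One flask operation adds a benzotriazole-stabilised α-ethoxypropargyl anion to a β-hydroxy methyl ketone (C1–C10, with C10 set by chelation to the C8 oxygen), unmasks the α'-hydroxy ynone and closes O–C3 5-endo-dig. It exploits the tertiary α-ketol hidden at C10/C1 and the enol-ether carbon C3. The precursor is an acyclic lactone ketone bearing a vinyl group; the ten-membered ring is then closed at C4=C5 by metathesis, reduced, and C8 inverted with tiglic acid.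

Key step: step 10

Remark on numbering: C1 ring ketone, C2 (=CH), C3 (O–C=), C4 (CHCH3), C5 (CH2), C6 (lactone O–CH), C7, C8 (ester O–CH), C9 (CH2), C10 (quaternary C–O), C11 (CHCH3), C12 (lactone C=O), C13/C14/C15 methyls on C11/C10/C4.

Remark on design: C8 is carried as its 8R epimer on purpose, because chelation then gives the required 10R centre; it is inverted in step 13. The aminal carbon of 5, 19 and 20 is a mixture and is lost in step 10.

Assumption: (S)-5-(hydroxymethyl)furan-2(5H)-one and 2-methylbut-1-en-3-yne are taken as commercially available.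

Step 1
Reactants: 1 2-methylbut-1-en-3-yne; 2 triethyl orthoformate
Product: 4 5,5-diethoxy-2-methylpent-1-en-3-yne, via alkynyl Grignard reagent 3 (not isolated)
Conditions: EtMgBr, THF, 0 to 40 °C; then 2, toluene, 85 °C
Reagents that add atoms: none
Why: Deprotonation of the terminal alkyne and substitution of one ethoxy group of the orthoester by the alkynylmagnesium reagent (orthoformate route to acetylenic acetals) should give the enyne acetal; no stereocenter.

Step 2
Reactants: 4 5,5-diethoxy-2-methylpent-1-en-3-yne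
Product: 5 1-(1-ethoxy-4-methylpent-4-en-2-yn-1-yl)-1H-benzotriazole (racemic)
Conditions: 1H-benzotriazole, toluene, 110 °C, 4 Å molecular sieves
Reagents that add atoms: 1H-benzotriazole, c1ccc2[nH]nnc2c1
Why: Thermal exchange of one ethoxy group of an acetal for benzotriazole (N,O-acetal formation) is the standard entry to benzotriazole-stabilised acyl-anion precursors; the new centre is racemic and is destroyed later.

Step 3
Reactants: 6 (S)-5-(hydroxymethyl)furan-2(5H)-one
Product: 7 (S)-5-{[(tert-butyldimethylsilyl)oxy]methyl}furan-2(5H)-one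
Conditions: TBSCl, imidazole, CH2Cl2, 0 °C to rt
Reagents that add atoms: tert-butyldimethylsilyl chloride, CC(C)(C)[Si](C)(C)Cl
Why: Silylation of the primary alcohol; the C6 stereocenter comes from the chiral pool.

Step 4
Reactants: 7 (S)-5-{[(tert-butyldimethylsilyl)oxy]methyl}furan-2(5H)-one; 8 1,3-dithiane
Product: 11 (3S,4S,5S)-5-{[(tert-butyldimethylsilyl)oxy]methyl}-4-(1,3-dithian-2-yl)-3-methyloxolan-2-one, via 2-lithio-1,3-dithiane 9 (not isolated), via lithium lactone enolate 10 (not isolated)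
Conditions: 8, n-BuLi, THF, −30 °C; DMPU, then 7, −78 °C; then MeI, −78 to −30 °C
Reagents that add atoms: iodomethane, CI
Why: Tandem conjugate addition–enolate alkylation on a butenolide: the dithiane anion (DMPU favours 1,4-addition) should add anti to the silyloxymethyl group (sets C7), and the enolate should be methylated anti to the new C7 substituent (sets C11).

Step 5
Reactants: 11 (3S,4S,5S)-5-{[(tert-butyldimethylsilyl)oxy]methyl}-4-(1,3-dithian-2-yl)-3-methyloxolan-2-one
Product: 12 (3S,4S,5S)-4-(1,3-dithian-2-yl)-5-(hydroxymethyl)-3-methyloxolan-2-one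
Conditions: HF·pyridine, THF, 0 °C to rt
Reagents that add atoms: none
Why: Fluoride-mediated cleavage of the silyl ether; the dithiane and the lactone are stable to these conditions.

Step 6
Reactants: 12 (3S,4S,5S)-4-(1,3-dithian-2-yl)-5-(hydroxymethyl)-3-methyloxolan-2-one
Product: 13 (2S,3S,4S)-3-(1,3-dithian-2-yl)-4-methyl-5-oxooxolane-2-carbaldehyde
Conditions: Dess–Martin periodinane, CH2Cl2, 0 °C to rt
Reagents that add atoms: none
Why: Dess–Martin oxidation of the primary alcohol under non-basic conditions should leave the α-oxygenated aldehyde centre and the thioacetal intact.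

Step 7
Reactants: 13 (2S,3S,4S)-3-(1,3-dithian-2-yl)-4-methyl-5-oxooxolane-2-carbaldehyde
Product: 14 (3S,4S,5R)-4-(1,3-dithian-2-yl)-5-ethenyl-3-methyloxolan-2-one
Conditions: Ph3PCH3Br, KN(SiMe3)2, THF, 0 °C; then 13, −78 to 0 °C
Reagents that add atoms: methyltriphenylphosphonium bromide, C[P+](c1ccccc1)(c1ccccc1)c1ccccc1.[Br-]
Why: Wittig methylenation of the aldehyde at low temperature should be faster than attack on the lactone; the all-trans ring substitution is the stable arrangement, so C6 is not at risk.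

Step 8
Reactants: 14 (3S,4S,5R)-4-(1,3-dithian-2-yl)-5-ethenyl-3-methyloxolan-2-one
Product: 15 (2R,3S,4S)-2-ethenyl-4-methyl-5-oxooxolane-3-carbaldehyde
Conditions: PhI(OCOCF3)2, MeCN/H2O, 0 °C
Reagents that add atoms: water, O
Why: Oxidative hydrolysis of the dithiane is fast at 0 °C and non-basic, so the terminal alkene and the epimerisable C7 centre should survive.

Step 9
Reactants: 15 (2R,3S,4S)-2-ethenyl-4-methyl-5-oxooxolane-3-carbaldehyde; 16 acetone
Product: 17 (3S,4R,5R)-5-ethenyl-4-[(1R)-1-hydroxy-3-oxobutyl]-3-methyloxolan-2-one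
Conditions: L-proline (30 mol%), DMSO/acetone, rt
Reagents that add atoms: none
Why: Proline-catalysed direct aldol reaction: the acetone enamine should add to the α-branched aldehyde under catalyst control, L-proline giving the 8R carbinol.

Step 10
Reactants: 17 (3S,4R,5R)-5-ethenyl-4-[(1R)-1-hydroxy-3-oxobutyl]-3-methyloxolan-2-one; 5 1-(1-ethoxy-4-methylpent-4-en-2-yn-1-yl)-1H-benzotriazole
Product: 22 (3S,4R,5R)-5-ethenyl-4-{(1R)-1-hydroxy-2-[(2R)-2-methyl-3-oxo-5-(prop-1-en-2-yl)-2,3-dihydrofuran-2-yl]ethyl}-3-methyloxolan-2-one, via chloromagnesium alkoxide 18 (not isolated), via lithiated benzotriazole reagent 19 (not isolated), via benzotriazole adduct 20 (not isolated), via hydroxy ynone 21 (not isolated)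
Conditions: 17, t-BuMgCl, THF, −78 °C; 5, n-BuLi, THF, −78 °C; combine, −78 to −40 °C; then 2 M HCl, EtOH, 0 to 40 °C
Reagents that add atoms: water, O
Why: The lithiated N,O-acetal 19 is a masked 4-methylpent-4-en-2-ynoyl anion; it should add through its α-carbon to the ketone of the magnesium chelate 18 (C1–C10), acid then hydrolyses the aminal to the α'-hydroxy ynone 21, and the tertiary hydroxyl adds to the ynone β-carbon (O–C3), all in one flask. The closest known reaction type is the benzotriazole-mediated alkynoyl-anion route from ketones to 2,2-disubstituted 3(2H)-furanones. The only ring closed is the furanone, by a 5-endo-dig oxa-Michael addition, which reversible conjugate addition of liberated benzotriazole or chloride can assist through addition–elimination. The new stereocenter C10 is set by 1,3-chelation: in the six-membered magnesium chelate with the C7 substituent pseudo-equatorial the nucleophile attacks axially, placing C8–O and C10–O anti along the C7–C1 backbone, that is 10R from the 8R carbinol. The step needs α- over γ-attack of the propargylic anion, secured by the hard, lithium-coordinated N,O-substituted carbon at low temperature, and ketone over lactone attack, secured by the magnesium-activated and intrinsically more electrophilic ketone.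

Step 11
Reactants: 22 (3S,4R,5R)-5-ethenyl-4-{(1R)-1-hydroxy-2-[(2R)-2-methyl-3-oxo-5-(prop-1-en-2-yl)-2,3-dihydrofuran-2-yl]ethyl}-3-methyloxolan-2-one
Product: 23 (4Z,6R,7R,8R,10R,11S)-8-hydroxy-3,10-epoxy-1-oxogermacra-2,4-dien-12,6-olide
Conditions: second-generation Hoveyda–Grubbs catalyst RuCl2(H2IMes)(=CH-C6H4-2-OiPr) (15 mol%), toluene (1 mM), 100 °C
Reagents that add atoms: none
Why: Ring-closing metathesis: the catalyst should load on the monosubstituted vinyl group and close onto the isopropenyl group with loss of ethene, the ring enforcing the Z trisubstituted C4=C5 alkene; the free hydroxyl is tolerated.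

Step 12
Reactants: 23 (4Z,6R,7R,8R,10R,11S)-8-hydroxy-3,10-epoxy-1-oxogermacra-2,4-dien-12,6-olide
Product: 24 (4S,6R,7R,8R,10R,11S)-8-hydroxy-3,10-epoxy-1-oxogermacr-2-en-12,6-olide
Conditions: H2 (1 atm), Rh/Al2O3, EtOAc, rt
Reagents that add atoms: none
Why: Heterogeneous hydrogenation should saturate only C4=C5 (the vinylogous-ester C2=C3 is deactivated and Rh/Al2O3 disfavours hydrogenolysis of the allylic C6–O bond); hydrogen should arrive on the outer, C2-side face of the alkene to give 4S, which is also the allylic-strain-minimised epimer at this epimerisable position.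

Step 13
Reactants: 24 (4S,6R,7R,8R,10R,11S)-8-hydroxy-3,10-epoxy-1-oxogermacr-2-en-12,6-olide; 25 tiglic acid
Product: 26 CNP0235937.1, (4S,6R,7S,8S,10R,11S)-3,10-epoxy-1-oxogermacr-2-en-12,6-olid-8-yl (E)-2-methylbut-2-enoate
Conditions: PPh3, diisopropyl azodicarboxylate, toluene, 0 °C to rt
Reagents that add atoms: none
Why: Mitsunobu esterification: the alkoxyphosphonium salt of the C8 carbinol should be displaced by tiglate with SN2 inversion (8R to 8S), installing the ester and the last stereocenter at once without touching the E alkene of the acid.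

Compound list
1 | 2-methylbut-1-en-3-yne | CC(=C)C#C | starting material
2 | triethyl orthoformate | CCOC(OCC)OCC | starting material
3 | (3-methylbut-3-en-1-yn-1-yl)magnesium bromide | CC(=C)C#C[Mg]Br | intermediate
4 | 5,5-diethoxy-2-methylpent-1-en-3-yne | CCOC(OCC)C#CC(C)=C | intermediate
5 | 1-(1-ethoxy-4-methylpent-4-en-2-yn-1-yl)-1H-benzotriazole (racemic) | CCOC(C#CC(C)=C)n1nnc2ccccc12 | intermediate
6 | (S)-5-(hydroxymethyl)furan-2(5H)-one | OC[C@H]1OC(=O)C=C1 | starting material
7 | (S)-5-{[(tert-butyldimethylsilyl)oxy]methyl}furan-2(5H)-one | CC(C)(C)[Si](C)(C)OC[C@H]1OC(=O)C=C1 | intermediate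
8 | 1,3-dithiane | C1CSCSC1 | starting material
9 | 2-lithio-1,3-dithiane | [Li]C1SCCCS1 | intermediate
10 | lithium enolate of (4S,5S)-5-{[(tert-butyldimethylsilyl)oxy]methyl}-4-(1,3-dithian-2-yl)oxolan-2-one | [Li+].CC(C)(C)[Si](C)(C)OC[C@H]1OC([O-])=C[C@@H]1C1SCCCS1 | intermediate
11 | (3S,4S,5S)-5-{[(tert-butyldimethylsilyl)oxy]methyl}-4-(1,3-dithian-2-yl)-3-methyloxolan-2-one | CC(C)(C)[Si](C)(C)OC[C@H]1OC(=O)[C@@H](C)[C@@H]1C1SCCCS1 | intermediate
12 | (3S,4S,5S)-4-(1,3-dithian-2-yl)-5-(hydroxymethyl)-3-methyloxolan-2-one | OC[C@H]1OC(=O)[C@@H](C)[C@@H]1C1SCCCS1 | intermediate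
13 | (2S,3S,4S)-3-(1,3-dithian-2-yl)-4-methyl-5-oxooxolane-2-carbaldehyde | O=C[C@H]1OC(=O)[C@@H](C)[C@@H]1C1SCCCS1 | intermediate
14 | (3S,4S,5R)-4-(1,3-dithian-2-yl)-5-ethenyl-3-methyloxolan-2-one | C=C[C@H]1OC(=O)[C@@H](C)[C@@H]1C1SCCCS1 | intermediate
15 | (2R,3S,4S)-2-ethenyl-4-methyl-5-oxooxolane-3-carbaldehyde | C=C[C@H]1OC(=O)[C@@H](C)[C@@H]1C=O | intermediate
16 | acetone | CC(C)=O | starting material
17 | (3S,4R,5R)-5-ethenyl-4-[(1R)-1-hydroxy-3-oxobutyl]-3-methyloxolan-2-one | C=C[C@H]1OC(=O)[C@@H](C)[C@@H]1[C@H](O)CC(C)=O | intermediate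
18 | chloromagnesium alkoxide of 17 | C=C[C@H]1OC(=O)[C@@H](C)[C@@H]1[C@H](O[Mg]Cl)CC(C)=O | intermediate
19 | [1-(1H-benzotriazol-1-yl)-1-ethoxy-4-methylpent-4-en-2-yn-1-yl]lithium | CCOC([Li])(C#CC(C)=C)n1nnc2ccccc12 | intermediate
20 | (3S,4R,5R)-4-[(1R,3R)-4-(1H-benzotriazol-1-yl)-4-ethoxy-1,3-dihydroxy-3,7-dimethyloct-7-en-5-yn-1-yl]-5-ethenyl-3-methyloxolan-2-one (mixture at the aminal carbon) | C=C[C@H]1OC(=O)[C@@H](C)[C@@H]1[C@H](O)C[C@@](C)(O)C(OCC)(C#CC(C)=C)n1nnc2ccccc12 | intermediate
21 | (3S,4R,5R)-4-[(1R,3R)-1,3-dihydroxy-3,7-dimethyl-4-oxooct-7-en-5-yn-1-yl]-5-ethenyl-3-methyloxolan-2-one | C=C[C@H]1OC(=O)[C@@H](C)[C@@H]1[C@H](O)C[C@@](C)(O)C(=O)C#CC(C)=C | intermediate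
22 | (3S,4R,5R)-5-ethenyl-4-{(1R)-1-hydroxy-2-[(2R)-2-methyl-3-oxo-5-(prop-1-en-2-yl)-2,3-dihydrofuran-2-yl]ethyl}-3-methyloxolan-2-one | C=C[C@H]1OC(=O)[C@@H](C)[C@@H]1[C@H](O)C[C@@]2(C)OC(=CC2=O)C(C)=C | intermediate
23 | (4Z,6R,7R,8R,10R,11S)-8-hydroxy-3,10-epoxy-1-oxogermacra-2,4-dien-12,6-olide | O[C@@H]1C[C@@]2(C)OC(=CC2=O)/C(C)=C\[C@H]2OC(=O)[C@@H](C)[C@H]12 | intermediate
24 | (4S,6R,7R,8R,10R,11S)-8-hydroxy-3,10-epoxy-1-oxogermacr-2-en-12,6-olide | O[C@@H]1C[C@@]2(C)OC(=CC2=O)[C@@H](C)C[C@H]2OC(=O)[C@@H](C)[C@H]12 | intermediate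
25 | tiglic acid, (E)-2-methylbut-2-enoic acid | C/C=C(\C)C(=O)O | starting material
26 | CNP0235937.1, (4S,6R,7S,8S,10R,11S)-3,10-epoxy-1-oxogermacr-2-en-12,6-olid-8-yl (E)-2-methylbut-2-enoate | C/C=C(\C)C(=O)O[C@H]1C[C@@]2(C)OC(=CC2=O)[C@@H](C)C[C@H]2OC(=O)[C@@H](C)[C@H]12 | target

Total step count: 13. Longest linear sequence: 11 steps (steps 3 to 13); steps 1 and 2 prepare reagent 5.

Steps most likely to fail

Step 10. The delocalised propargylic anion may attack through its remote (allenyl) terminus, the congested addition may revert before unmasking, or the 1,3-induction at C10 may be weak. Fallback, setting out from 17 and coming back at 22: the two bonds are made in separate classical steps. Ethynylmagnesium bromide and methacrolein give 2-methylpent-1-en-4-yn-3-ol F1. Its dianion (n-BuLi, two equivalents) is added to the chelated ketone 18 to give the triol (3S,4R,5R)-5-ethenyl-3-methyl-4-[(1R,3R)-1,3,6-trihydroxy-3,7-dimethyloct-7-en-4-yn-1-yl]oxolan-2-one F2; this is a non-ambident acetylide addition that forms C1–C10 under the same chelation control. MnO2 then oxidises only the propargylic and allylic carbinol to the γ-hydroxy ynone (3S,4R,5R)-4-[(1R,3R)-1,3-dihydroxy-3,7-dimethyl-6-oxooct-7-en-4-yn-1-yl]-5-ethenyl-3-methyloxolan-2-one F3. Et2NH followed by AcOH (amine conjugate addition, hydrolysis, cyclodehydration) transposes the oxygen and closes O–C3 to give 22.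

Step 11. The catalyst may fail to engage the conjugated 1,1-disubstituted alkene, leaving oligomers formed through the vinyl group. Fallback, setting out from 17 and coming back at 23: a relay ring-closing metathesis. Commercial (E)-3-methylpent-2-en-4-yn-1-ol is O-allylated (NaH, allyl bromide) to (E)-3-methyl-5-(prop-2-en-1-yloxy)pent-3-en-1-yne F4. As in steps 1 and 2 this is converted into the acetal (E)-1,1-diethoxy-4-methyl-6-(prop-2-en-1-yloxy)hex-4-en-2-yne F5 and the reagent 1-[(E)-1-ethoxy-4-methyl-6-(prop-2-en-1-yloxy)hex-4-en-2-yn-1-yl]-1H-benzotriazole F6. F6 replaces 5 in the conditions of step 10 to give the relay furanone (3S,4R,5R)-5-ethenyl-4-{(1R)-1-hydroxy-2-[(2R)-2-methyl-3-oxo-5-[(E)-4-(prop-2-en-1-yloxy)but-2-en-2-yl]-2,3-dihydrofuran-2-yl]ethyl}-3-methyloxolan-2-one F7. The same ruthenium catalyst then loads on the allyl ether, expels 2,5-dihydrofuran and is delivered to C4, so that closure onto the vinyl group gives 23.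

Step 13. The hindered ring carbinol may not be activated, or the alkoxyphosphonium salt may eliminate towards C9 instead of being displaced. Fallback, setting out from 24 and coming back at 26: 24 is converted with ClCH2SO2Cl and pyridine into its chloromethanesulfonate, (4S,6R,7S,8R,10R,11S)-3,10-epoxy-1-oxogermacr-2-en-12,6-olid-8-yl chloromethanesulfonate F8. F8 is displaced with cesium tiglate (from 25 and Cs2CO3, 18-crown-6, toluene) with inversion at C8 to give 26.

Further compounds
F1 | step 10 | 2-methylpent-1-en-4-yn-3-ol (racemic) | C#CC(O)C(C)=C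
F2 | step 10 | (3S,4R,5R)-5-ethenyl-3-methyl-4-[(1R,3R)-1,3,6-trihydroxy-3,7-dimethyloct-7-en-4-yn-1-yl]oxolan-2-one (mixture at the propargylic carbinol) | C=C[C@H]1OC(=O)[C@@H](C)[C@@H]1[C@H](O)C[C@@](C)(O)C#CC(O)C(C)=C
F3 | step 10 | (3S,4R,5R)-4-[(1R,3R)-1,3-dihydroxy-3,7-dimethyl-6-oxooct-7-en-4-yn-1-yl]-5-ethenyl-3-methyloxolan-2-one | C=C[C@H]1OC(=O)[C@@H](C)[C@@H]1[C@H](O)C[C@@](C)(O)C#CC(=O)C(C)=C
F4 | step 11 | (E)-3-methyl-5-(prop-2-en-1-yloxy)pent-3-en-1-yne | C#C/C(C)=C/COCC=C
F5 | step 11 | (E)-1,1-diethoxy-4-methyl-6-(prop-2-en-1-yloxy)hex-4-en-2-yne | CCOC(OCC)C#C/C(C)=C/COCC=C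
F6 | step 11 | 1-[(E)-1-ethoxy-4-methyl-6-(prop-2-en-1-yloxy)hex-4-en-2-yn-1-yl]-1H-benzotriazole (racemic) | CCOC(C#C/C(C)=C/COCC=C)n1nnc2ccccc12
F7 | step 11 | (3S,4R,5R)-5-ethenyl-4-{(1R)-1-hydroxy-2-[(2R)-2-methyl-3-oxo-5-[(E)-4-(prop-2-en-1-yloxy)but-2-en-2-yl]-2,3-dihydrofuran-2-yl]ethyl}-3-methyloxolan-2-one | C=C[C@H]1OC(=O)[C@@H](C)[C@@H]1[C@H](O)C[C@@]2(C)OC(=CC2=O)/C(C)=C/COCC=C
F8 | step 13 | (4S,6R,7S,8R,10R,11S)-3,10-epoxy-1-oxogermacr-2-en-12,6-olid-8-yl chloromethanesulfonate | ClCS(=O)(=O)O[C@@H]1C[C@@]2(C)OC(=CC2=O)[C@@H](C)C[C@H]2OC(=O)[C@@H](C)[C@H]12
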